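**Strategy**

The route rests on cutting the α-methylene-γ-lactone away from the carbocycle at O1–C15a and C3–C3a. The lactone oxygen sits on an allylic carbon (C15a) next to the C14=C15 alkene of the 14-membered ring, so C3a–C15a–C15=C14 is the retron of a 1,2-carbo-oxygenation of a ring 1,3-diene. The key step is a palladium-catalysed [3+2] heteroannulation of 2-bromoacrylic acid onto the (E,E)-diene of a macrocyclic tetraene acetate. It forms the C–C and C–O bonds and both ring-fusion stereocentres at once, brings in the exocyclic methylene and delivers the target directly. The tetraene is built from (2E,6E)-farnesol by methylenation, ω-oxidation, Brown allylation and diene–ene ring-closing metathesis.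

Key step: step 8

Remark on numbering: target atoms follow cyclotetradeca[b]furan numbering: O1, C2 (C=O), C3 (=CH2), C3a, C4, C5 (OAc), C6 to C14, C15, C15a.

Remark (assumption on the chemistry): on the chloride-ligated π-allylpalladium intermediate the tethered carboxylate is taken to attack from the face opposite the metal, the usual course for carboxylates. This is why the 12E diene, not the 12Z isomer, is the chosen precursor.

**Route**

Step 1
Reactants: 1 (2E,6E)-farnesol
Product: 2 (2E,6E)-farnesal
Conditions: activated MnO2 (excess), CH2Cl2, rt
Reagents that add atoms: none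
Why: Allylic oxidation on MnO2 should convert only the primary allylic alcohol to the enal, without over-oxidation and without loss of the 2E geometry.

Step 2
Reactants: 2 (2E,6E)-farnesal
Product: 3 (3E,7E)-4,8,12-trimethyltrideca-1,3,7,11-tetraene
Conditions: Ph3PCH3Br, KHMDS, THF, 0 °C; then 2, −78 °C → rt
Reagents that add atoms: methyltriphenylphosphonium bromide, C[P+](c1ccccc1)(c1ccccc1)c1ccccc1.[Br-]
Why: Wittig methylenation with the non-stabilised ylide should add 1,2 to the enal and leave the E geometry of the trisubstituted alkene, now part of a terminal diene, unchanged.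

Step 3
Reactants: 3 (3E,7E)-4,8,12-trimethyltrideca-1,3,7,11-tetraene
Product: 4 (2E,6E,10E)-2,6,10-trimethyltrideca-2,6,10,12-tetraen-1-ol
Conditions: SeO2 (0.3 equiv), t-BuOOH (2 equiv), salicylic acid (cat.), CH2Cl2, 0 °C → rt
Reagents that add atoms: tert-butyl hydroperoxide, CC(C)(C)OO (terminal oxygen source, relayed by catalytic selenium dioxide, O=[Se]=O)
Why: Riley allylic oxidation (ene reaction, then [2,3]-sigmatropic shift) should pick the most electron-rich and least hindered alkene, the terminal isopropylidene, and hydroxylate its E methyl group, while the less nucleophilic conjugated diene is expected to be tolerated.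

Step 4
Reactants: 4 (2E,6E,10E)-2,6,10-trimethyltrideca-2,6,10,12-tetraen-1-ol
Product: 5 (2E,6E,10E)-2,6,10-trimethyltrideca-2,6,10,12-tetraenal
Conditions: activated MnO2 (excess), CH2Cl2, rt
Reagents that add atoms: none
Why: MnO2 allylic oxidation should give the E enal and leave the diene and the other alkenes untouched.

Step 5
Reactants: 5 (2E,6E,10E)-2,6,10-trimethyltrideca-2,6,10,12-tetraenal
Product: 7 (3E,7E,11E,13R)-4,8,12-trimethylhexadeca-1,3,7,11,15-pentaen-13-ol, via diisopinocampheylborinate ester 6 (not isolated)
Conditions: lIpc2BOMe [(+)-B-methoxydiisopinocampheylborane, from (−)-α-pinene], allylMgBr, Et2O, −78 °C → rt; then 5, −78 °C; NaOH, H2O2, 0 °C → rt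
Reagents that add atoms: allylmagnesium bromide, C=CC[Mg]Br (allyl group, relayed by lIpc2B(allyl), C=CCB([C@H]1C[C@H]2C[C@@H]([C@@H]1C)C2(C)C)[C@H]1C[C@H]2C[C@@H]([C@@H]1C)C2(C)C)
Why: Brown allylboration through a closed chair transition state is reagent-controlled, and the isopinocampheyl groups from (−)-α-pinene should direct allyl to the aldehyde face that gives the 13R carbinol (the sense this antipode shows with aryl and alkenyl aldehydes).

Step 6
Reactants: 7 (3E,7E,11E,13R)-4,8,12-trimethylhexadeca-1,3,7,11,15-pentaen-13-ol
Product: 8 (3E,7E,11E,13R)-4,8,12-trimethylhexadeca-1,3,7,11,15-pentaen-13-yl acetate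
Conditions: Ac2O, pyridine, DMAP (cat.), CH2Cl2, 0 °C → rt
Reagents that add atoms: acetic anhydride, CC(=O)OC(C)=O
Why: DMAP-catalysed acylation installs the acetate of the target with retention at the carbinol carbon, and it removes a free hydroxyl that could later add to the methylene lactone.

Step 7
Reactants: 8 (3E,7E,11E,13R)-4,8,12-trimethylhexadeca-1,3,7,11,15-pentaen-13-yl acetate
Product: 9 (1R,2E,6E,10E,12E)-2,6,10-trimethylcyclotetradeca-2,6,10,12-tetraen-1-yl acetate
Conditions: Grubbs second-generation catalyst (10 mol%), CH2Cl2 (1 mM), 40 °C
Reagents that add atoms: none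
Why: Diene–ene ring-closing metathesis should start at the isolated monosubstituted alkene and close onto the unsubstituted diene terminus, with the three trisubstituted alkenes inert and the conjugated 12E alkene favoured under the reversible conditions.

Step 8
Reactants: 9 (1R,2E,6E,10E,12E)-2,6,10-trimethylcyclotetradeca-2,6,10,12-tetraen-1-yl acetate; 10 2-bromoacrylic acid
Product: 11 (3aS,5R,6E,10E,14E,15aS)-6,10,14-trimethyl-3-methylidene-2-oxo-2,3,3a,4,5,8,9,12,13,15a-decahydrocyclotetradeca[b]furan-5-yl acetate (target)
Conditions: Pd(OAc)2 (10 mol%), n-Bu4NCl (1 equiv), K2CO3 (3 equiv), DMF, 70 °C; 10 (2 equiv) added over 6 h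
Reagents that add atoms: 2-bromoacrylic acid 10, C=C(Br)C(=O)O
Why: Pd(0) inserts into the C–Br bond of the carboxylate of 10, the alkenylpalladium adds syn across the less substituted, 1,2-disubstituted terminus of the ring diene (C12=C13 of 9, which become C15a and C3a) to give a syn,syn-π-allylpalladium over C15a–C15–C14, and the tethered carboxylate attacks C15a on the face opposite palladium and releases Pd(0). The closest known reaction type is the Larock heteroannulation of 1,3-dienes by vinylic halides that carry a carboxylic acid, a [3+2] carbo-oxygenation. The γ-lactone closes 5-exo at the proximal allyl terminus, since attack at C14 would need a seven-membered ring. C3a is set by the face of carbopalladation, expected to be the peripheral face of the diene in the ring conformer that keeps the C5 acetoxy group on the outside (substrate control from C5); C15a then follows stereospecifically, because syn C–C and anti C–O bond formation across the E alkene give the cis ring fusion and the syn,syn-allyl returns the 14E alkene. The step needs site selectivity for the conjugated diene over the three isolated trisubstituted alkenes (only the diene gives a stabilised π-allyl), regioselectivity for C13 over the methyl-bearing diene terminus (sterics), and survival of the hindered allylic acetate, which phosphine-free, chloride-ligated palladium should ionise far more slowly than it inserts into the activated C–Br bond.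

**Compound list**

1 | (2E,6E)-farnesol, (2E,6E)-3,7,11-trimethyldodeca-2,6,10-trien-1-ol | OC/C=C(C)/CC/C=C(C)/CCC=C(C)C | starting material
2 | (2E,6E)-farnesal | O=C/C=C(C)/CC/C=C(C)/CCC=C(C)C | intermediate
3 | (3E,7E)-4,8,12-trimethyltrideca-1,3,7,11-tetraene | C=C/C=C(C)/CC/C=C(C)/CCC=C(C)C | intermediate
4 | (2E,6E,10E)-2,6,10-trimethyltrideca-2,6,10,12-tetraen-1-ol | C=C/C=C(C)/CC/C=C(C)/CC/C=C(C)/CO | intermediate
5 | (2E,6E,10E)-2,6,10-trimethyltrideca-2,6,10,12-tetraenal | C=C/C=C(C)/CC/C=C(C)/CC/C=C(C)/C=O | intermediate
6 | O-diisopinocampheylboryl ether (borinate ester) of alcohol 7 | C=C/C=C(C)/CC/C=C(C)/CC/C=C(C)/[C@H](OB([C@H]1C[C@H]2C[C@@H]([C@@H]1C)C2(C)C)[C@H]1C[C@H]2C[C@@H]([C@@H]1C)C2(C)C)CC=C | intermediate (not isolated)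
7 | (3E,7E,11E,13R)-4,8,12-trimethylhexadeca-1,3,7,11,15-pentaen-13-ol | C=C/C=C(C)/CC/C=C(C)/CC/C=C(C)/[C@H](O)CC=C | intermediate
8 | (3E,7E,11E,13R)-4,8,12-trimethylhexadeca-1,3,7,11,15-pentaen-13-yl acetate | C=C/C=C(C)/CC/C=C(C)/CC/C=C(C)/[C@H](OC(C)=O)CC=C | intermediate
9 | (1R,2E,6E,10E,12E)-2,6,10-trimethylcyclotetradeca-2,6,10,12-tetraen-1-yl acetate | C1/C=C(C)/CC/C=C(C)/[C@H](OC(C)=O)C/C=C/C=C(C)/C1 | intermediate
10 | 2-bromoacrylic acid | C=C(Br)C(=O)O | starting material
11 | (3aS,5R,6E,10E,14E,15aS)-6,10,14-trimethyl-3-methylidene-2-oxo-2,3,3a,4,5,8,9,12,13,15a-decahydrocyclotetradeca[b]furan-5-yl acetate | C=C1C(=O)O[C@H]2/C=C(\C)CC/C=C(\C)CC/C=C(\C)[C@H](OC(C)=O)C[C@@H]12 | target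

**Step count**

Total step count: 8
Longest linear sequence: 8 steps (1 → 11)

**Steps most likely to fail**

Step 8 (key step). The carbopalladation of an internal diene terminus may be slow, so that decomposition of the bromoacrylate and ionisation of the allylic acetate by Pd(0) compete. Facial selectivity at C3a rests only on the ring conformation and may be poor. Inner-sphere (syn) C–O bond formation may compete with anti attack and erode the cis ring fusion.

Step 7. The ring may close with poor E/Z selectivity at the new C12=C13 bond, and the catalyst may be held up as a stabilised vinylcarbene at the diene, giving oligomers. The fallback sets out from 8 and comes back at 9, and moves control of geometry from the metathesis to a separate thermodynamic step. The ring closure would be driven to conversion without regard to geometry, which should give 9 mixed with its 12Z isomer F1. The mixture would then be equilibrated through reversible iodine-atom addition to the conjugated diene (cat. I2, CH2Cl2, visible light), expected to favour the 12E isomer 9.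

Step 3. Selenium dioxide may attack the conjugated diene (ene reaction or cycloaddition) or the internal alkene, and over-oxidation may occur. The fallback sets out from 2 and comes back at 4, and carries out the ω-oxidation before the diene exists. Farnesal 2, whose C2=C3 bond is deactivated by the aldehyde, would be treated with SeO2 (cat.) and t-BuOOH to give (2E,6E,10E)-12-hydroxyfarnesal F2. Wittig methylenation with excess Ph3P=CH2 would then give 4.

**Further compounds**

F1 | step 7 | (1R,2E,6E,10E,12Z)-2,6,10-trimethylcyclotetradeca-2,6,10,12-tetraen-1-yl acetate | C1/C=C(C)/CC/C=C(C)/[C@H](OC(C)=O)C/C=C\C=C(C)\C1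
F2 | step 3 | (2E,6E,10E)-12-hydroxy-3,7,11-trimethyldodeca-2,6,10-trienal (12-hydroxyfarnesal) | O=C/C=C(C)/CC/C=C(C)/CC/C=C(C)/CO
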